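The route rests on opening ring B between the tertiary carbinol carbon C4 and the ring-fusion methine C5 (eudesmane numbering). The key step exploits that C4 (C–OH, CH3) is bonded to C5, which continues through the ring A methylene C6 to the isopropenyl-bearing C7. A divalent-samarium ketyl at the C4 methyl ketone of an open-chain keto diene adds to a vinyl group on quaternary C10, closing ring B. The C6 radical then closes ring A onto an allylic acetate, whose reductive loss unveils the isopropenyl group. One operation builds both rings and sets C4, C5 and C7. The precursor's C1/C10 stereocentres come from an Ireland–Claisen rearrangement.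

Key step: step 10

Assumption: terpenoid carbons carry eudesmane numbers (C1–C15); the (S,S)-boron reagent of step 4 is taken to give the (2S,3R)-acid 10, and its mirror image would be used if the sense of induction proved opposite.

Step 1
Reactants: 1 phloroglucinol
Product: 2 1,3,5-tris(methoxymethoxy)benzene
Conditions: MOMCl, i-Pr2NEt, CH2Cl2/DMF, 0 °C → rt
Reagents that add atoms: chloromethyl methyl ether (MOMCl), COCCl
Why: Williamson-type O-alkylation of the three phenols with the hard electrophile MOMCl should give the tris-acetal, which later directs ortho-lithiation and comes off under mild acid; no stereocenter is formed.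

Step 2
Reactants: 2 1,3,5-tris(methoxymethoxy)benzene; 3 β-propiolactone
Product: 6 3-[2,4,6-tris(methoxymethoxy)phenyl]propanoic acid, via aryllithium 4 (not isolated), via arylmagnesium bromide 5 (not isolated)
Conditions: n-BuLi, THF, 0 °C; MgBr2·OEt2, −30 °C; CuI (10 mol%), then 3, −30 → 0 °C; cold 1 M HCl
Reagents that add atoms: none
Why: Directed ortho-lithiation between two MOM ethers, transmetalation and copper-catalysed SN2 opening of the β-lactone at its O–CH2 carbon (alkyl–oxygen cleavage) should deliver the 3-arylpropanoic acid without creating a stereocenter.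

Step 3
Reactants: 6 3-[2,4,6-tris(methoxymethoxy)phenyl]propanoic acid; 7 geraniol
Product: 8 (2E)-3,7-dimethylocta-2,6-dien-1-yl 3-[2,4,6-tris(methoxymethoxy)phenyl]propanoate
Conditions: DCC, DMAP (cat.), CH2Cl2, 0 °C → rt
Reagents that add atoms: none
Why: Steglich esterification joins the acid and the allylic alcohol under neutral conditions that leave the acetals and the (E)-trisubstituted alkene untouched.

Step 4
Reactants: 8 (2E)-3,7-dimethylocta-2,6-dien-1-yl 3-[2,4,6-tris(methoxymethoxy)phenyl]propanoate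
Product: 10 (2S,3R)-3-ethenyl-3,7-dimethyl-2-{[2,4,6-tris(methoxymethoxy)phenyl]methyl}oct-6-enoic acid, via boron ketene acetal 9 (not isolated)
Conditions: (4S,5S)-2-bromo-4,5-diphenyl-1,3-bis(4-methylbenzenesulfonyl)-1,3,2-diazaborolidine [made in the flask from the (S,S)-bis-sulfonamide and BBr3], i-Pr2NEt, CH2Cl2, −78 °C, then → 4 °C; aqueous work-up
Reagents that add atoms: none
Why: In this enantioselective Ireland–Claisen rearrangement, soft enolisation with the C2-symmetric boron bromide and i-Pr2NEt should give the Z(O)-boron ketene acetal (arylmethyl cis to O–B), whose chair transition state with the (E)-geranyl terminus (chain equatorial, methyl axial) sets C1 (S) and quaternary C10 (R) together while the chiral ligand selects the enolate face.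

Step 5
Reactants: 10 (2S,3R)-3-ethenyl-3,7-dimethyl-2-{[2,4,6-tris(methoxymethoxy)phenyl]methyl}oct-6-enoic acid
Product: 11 (2S,3R)-3-ethenyl-3,7-dimethyl-2-{[2,4,6-tris(methoxymethoxy)phenyl]methyl}oct-6-en-1-ol
Conditions: LiAlH4, THF, 0 °C → rt
Reagents that add atoms: none
Why: Hydride reduction of the carboxylic acid to the primary alcohol leaves the alkenes, the acetals and both stereocenters untouched.

Step 6
Reactants: 11 (2S,3R)-3-ethenyl-3,7-dimethyl-2-{[2,4,6-tris(methoxymethoxy)phenyl]methyl}oct-6-en-1-ol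
Product: 13 (3E,5R,6R)-6-ethenyl-6,10-dimethyl-5-{[2,4,6-tris(methoxymethoxy)phenyl]methyl}undeca-3,9-dien-2-one, via aldehyde 12 (not isolated)
Conditions: DMP (1,1,1-triacetoxy-1,1-dihydro-1,2-benziodoxol-3(1H)-one), NaHCO3, CH2Cl2, 0 °C → rt; then (MeO)2P(O)CH2C(O)CH3, LiCl, i-Pr2NEt, MeCN, rt
Reagents that add atoms: dimethyl (2-oxopropyl)phosphonate, CC(=O)CP(=O)(OC)OC
Why: Hypervalent-iodine oxidation of the primary alcohol followed directly by a Horner–Wadsworth–Emmons olefination under mild LiCl/amine conditions should give the (E)-enone (C3, C4 and C15 added) without epimerising the α-stereocenter C1 of the aldehyde.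

Step 7
Reactants: 13 (3E,5R,6R)-6-ethenyl-6,10-dimethyl-5-{[2,4,6-tris(methoxymethoxy)phenyl]methyl}undeca-3,9-dien-2-one
Product: 14 (5S,6R)-6-ethenyl-6,10-dimethyl-5-{[2,4,6-tris(methoxymethoxy)phenyl]methyl}undec-9-en-2-one
Conditions: [(Ph3P)CuH]6 (0.3 equiv), H2O, THF/toluene, rt
Reagents that add atoms: none
Why: Copper hydride conjugate reduction delivers hydride only to the β-carbon of the enone, so the vinyl and trisubstituted alkenes survive and water protonates the copper enolate to the saturated methyl ketone.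

Step 8
Reactants: 14 (5S,6R)-6-ethenyl-6,10-dimethyl-5-{[2,4,6-tris(methoxymethoxy)phenyl]methyl}undec-9-en-2-one
Product: 15 (5S,6R,9E)-6-ethenyl-11-hydroxy-6,10-dimethyl-5-{[2,4,6-tris(methoxymethoxy)phenyl]methyl}undec-9-en-2-one
Conditions: SeO2 (cat.), t-BuOOH, salicylic acid (cat.), CH2Cl2, rt
Reagents that add atoms: tert-butyl hydroperoxide, CC(C)(C)OO
Why: Allylic oxidation with catalytic SeO2 (ene reaction then 2,3-sigmatropic shift) should hydroxylate the (E)-methyl group of the only trisubstituted alkene, the vinyl group and the ketone being far less reactive under these conditions.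

Step 9
Reactants: 15 (5S,6R,9E)-6-ethenyl-11-hydroxy-6,10-dimethyl-5-{[2,4,6-tris(methoxymethoxy)phenyl]methyl}undec-9-en-2-one
Product: 16 (2E,6R,7S)-6-ethenyl-2,6-dimethyl-10-oxo-7-{[2,4,6-tris(methoxymethoxy)phenyl]methyl}undec-2-en-1-yl acetate
Conditions: Ac2O, pyridine, DMAP (cat.), CH2Cl2, 0 °C
Reagents that add atoms: acetic anhydride, CC(=O)OC(C)=O
Why: Acylation of the primary allylic alcohol installs the acetate that serves as the leaving group of the β-elimination in the next step.

Step 10
Reactants: 16 (2E,6R,7S)-6-ethenyl-2,6-dimethyl-10-oxo-7-{[2,4,6-tris(methoxymethoxy)phenyl]methyl}undec-2-en-1-yl acetate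
Product: 18 (1R,4S,4aS,7R,8aR)-1,4a-dimethyl-7-(prop-1-en-2-yl)-4-{[2,4,6-tris(methoxymethoxy)phenyl]methyl}decahydronaphthalen-1-ol, via cyclohexylmethyl radical 17 (not isolated)
Conditions: SmI2 (2.5 equiv, added slowly), HMPA, t-BuOH, THF (high dilution), 0 °C → rt
Reagents that add atoms: none
Why: Electron transfer from SmI2/HMPA to the methyl ketone gives a ketyl that adds 6-exo-trig to the vinyl group on C10 (C4–C5 bond, ring B), the primary C6 radical adds 6-exo-trig to the CH terminus of the allylic acetate alkene (C6–C7 bond, ring A), and the tertiary C11 radical is reduced to an alkylsamarium that expels acetate to give the isopropenyl group. The closest known reaction types are the SmI2-mediated ketyl–olefin cyclisation of unactivated olefinic ketones and the sequential ketyl–olefin coupling/β-elimination. Both rings close through chair transition states: in ring B the arylmethyl group on C1 and the C9 chain on C10 sit equatorial and the C10 methyl axial, so the vinyl terminus C6 is equatorial and H5 ends anti to the angular methyl (trans ring fusion). At C4 the bulky samarium-bound oxygen takes the equatorial site away from the axial C10 methyl, leaving the C4 methyl axial and the hydroxyl α, and at C7 the alkene is equatorial in the second chair, giving the equatorial isopropenyl group. The step needs each cyclisation to outrun reduction of the ketyl and of the C6 radical, which slow addition of SmI2 at high dilution and the quaternary C10 (gem-dialkyl effect) should secure, and it needs the ketyl to choose the vinyl group, which ring size (six against eight) ensures.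

Step 11
Reactants: 18 (1R,4S,4aS,7R,8aR)-1,4a-dimethyl-7-(prop-1-en-2-yl)-4-{[2,4,6-tris(methoxymethoxy)phenyl]methyl}decahydronaphthalen-1-ol
Product: 20 3-{[(1S,4R,4aR,6R,8aS)-4-hydroxy-4,8a-dimethyl-6-(prop-1-en-2-yl)decahydronaphthalen-1-yl]methyl}-2,4,6-tris(methoxymethoxy)-5-(3-methylbutanoyl)benzaldehyde, via lithium aminal alkoxide 19 (not isolated)
Conditions: n-BuLi (2.2 equiv), THF, 0 °C; DMF, −78 °C; s-BuLi, TMEDA, −78 → −30 °C; N-methoxy-N,3-dimethylbutanamide, −78 → 0 °C; aq. NH4Cl
Reagents that add atoms: N,N-dimethylformamide, CN(C)C=O; N-methoxy-N,3-dimethylbutanamide, CC(C)CC(=O)N(C)OC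
Why: Ortho-lithiation between two MOM ethers and formylation with DMF give a lithium aminal alkoxide that masks the aldehyde in the flask, so a second ortho-lithiation at the last ring position and acylation with the N-methoxy-N-methyl amide (stable tetrahedral adduct) should install both carbonyl groups, released on aqueous work-up, without touching any stereocenter.

Step 12
Reactants: 20 3-{[(1S,4R,4aR,6R,8aS)-4-hydroxy-4,8a-dimethyl-6-(prop-1-en-2-yl)decahydronaphthalen-1-yl]methyl}-2,4,6-tris(methoxymethoxy)-5-(3-methylbutanoyl)benzaldehyde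
Product: 21 2,4,6-trihydroxy-3-{[(1S,4R,4aR,6R,8aS)-4-hydroxy-4,8a-dimethyl-6-(prop-1-en-2-yl)decahydronaphthalen-1-yl]methyl}-5-(3-methylbutanoyl)benzaldehyde (target)
Conditions: HCl (3 M aq.), MeOH/THF, rt
Reagents that add atoms: none
Why: Acid-catalysed acetal exchange with methanol should remove the three aryl MOM ethers, each activated by an ortho carbonyl group, under conditions mild enough for the tertiary alcohol and the isopropenyl group.

Compound list
1 | phloroglucinol (benzene-1,3,5-triol) | Oc1cc(O)cc(O)c1 | starting material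
2 | 1,3,5-tris(methoxymethoxy)benzene | COCOc1cc(OCOC)cc(OCOC)c1 | intermediate
3 | β-propiolactone (oxetan-2-one) | O=C1CCO1 | starting material
4 | [2,4,6-tris(methoxymethoxy)phenyl]lithium (not isolated) | [Li]c1c(OCOC)cc(OCOC)cc1OCOC | intermediate
5 | [2,4,6-tris(methoxymethoxy)phenyl]magnesium bromide (not isolated) | Br[Mg]c1c(OCOC)cc(OCOC)cc1OCOC | intermediate
6 | 3-[2,4,6-tris(methoxymethoxy)phenyl]propanoic acid | OC(=O)CCc1c(OCOC)cc(OCOC)cc1OCOC | intermediate
7 | geraniol, (2E)-3,7-dimethylocta-2,6-dien-1-ol | CC(C)=CCC/C(C)=C/CO | starting material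
8 | (2E)-3,7-dimethylocta-2,6-dien-1-yl 3-[2,4,6-tris(methoxymethoxy)phenyl]propanoate | CC(C)=CCC/C(C)=C/COC(=O)CCc1c(OCOC)cc(OCOC)cc1OCOC | intermediate
9 | Z(O)-boron ketene acetal of 8 carrying the (4S,5S)-4,5-diphenyl-1,3-bis(4-methylbenzenesulfonyl)-1,3,2-diazaborolidin-2-yl group on oxygen (not isolated) | COCOc1cc(OCOC)c(C/C=C(\OB2N(S(=O)(=O)c3ccc(C)cc3)[C@@H](c3ccccc3)[C@H](c3ccccc3)N2S(=O)(=O)c2ccc(C)cc2)OC/C=C(\C)CCC=C(C)C)c(OCOC)c1 | intermediate
10 | (2S,3R)-3-ethenyl-3,7-dimethyl-2-{[2,4,6-tris(methoxymethoxy)phenyl]methyl}oct-6-enoic acid | CC(C)=CCC[C@](C)(C=C)[C@H](Cc1c(OCOC)cc(OCOC)cc1OCOC)C(=O)O | intermediate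
11 | (2S,3R)-3-ethenyl-3,7-dimethyl-2-{[2,4,6-tris(methoxymethoxy)phenyl]methyl}oct-6-en-1-ol | CC(C)=CCC[C@](C)(C=C)[C@H](Cc1c(OCOC)cc(OCOC)cc1OCOC)CO | intermediate
12 | (2S,3R)-3-ethenyl-3,7-dimethyl-2-{[2,4,6-tris(methoxymethoxy)phenyl]methyl}oct-6-enal (not isolated) | CC(C)=CCC[C@](C)(C=C)[C@H](Cc1c(OCOC)cc(OCOC)cc1OCOC)C=O | intermediate
13 | (3E,5R,6R)-6-ethenyl-6,10-dimethyl-5-{[2,4,6-tris(methoxymethoxy)phenyl]methyl}undeca-3,9-dien-2-one | CC(C)=CCC[C@](C)(C=C)[C@H](Cc1c(OCOC)cc(OCOC)cc1OCOC)/C=C/C(C)=O | intermediate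
14 | (5S,6R)-6-ethenyl-6,10-dimethyl-5-{[2,4,6-tris(methoxymethoxy)phenyl]methyl}undec-9-en-2-one | CC(C)=CCC[C@](C)(C=C)[C@H](Cc1c(OCOC)cc(OCOC)cc1OCOC)CCC(C)=O | intermediate
15 | (5S,6R,9E)-6-ethenyl-11-hydroxy-6,10-dimethyl-5-{[2,4,6-tris(methoxymethoxy)phenyl]methyl}undec-9-en-2-one | OC/C(C)=C/CC[C@](C)(C=C)[C@H](Cc1c(OCOC)cc(OCOC)cc1OCOC)CCC(C)=O | intermediate
16 | (2E,6R,7S)-6-ethenyl-2,6-dimethyl-10-oxo-7-{[2,4,6-tris(methoxymethoxy)phenyl]methyl}undec-2-en-1-yl acetate | CC(=O)OC/C(C)=C/CC[C@](C)(C=C)[C@H](Cc1c(OCOC)cc(OCOC)cc1OCOC)CCC(C)=O | intermediate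
17 | ring B cyclohexylmethyl radical (C6 radical, samarium alkoxide at C4) formed by the first ring closure (not isolated) | [CH2][C@H]1[C@](C)(O[Sm](I)I)CC[C@@H](Cc2c(OCOC)cc(OCOC)cc2OCOC)[C@]1(C)CC/C=C(\C)COC(C)=O | intermediate
18 | (1R,4S,4aS,7R,8aR)-1,4a-dimethyl-7-(prop-1-en-2-yl)-4-{[2,4,6-tris(methoxymethoxy)phenyl]methyl}decahydronaphthalen-1-ol | C=C(C)[C@@H]1CC[C@@]2(C)[C@H](Cc3c(OCOC)cc(OCOC)cc3OCOC)CC[C@@](C)(O)[C@@H]2C1 | intermediate
19 | dilithium salt of the aryl(dimethylamino)methanol from 18 and DMF, tertiary alkoxide also lithiated, both epimers at the aminal carbon (not isolated) | C=C(C)[C@@H]1CC[C@@]2(C)[C@H](Cc3c(OCOC)c(C(O[Li])N(C)C)c(OCOC)cc3OCOC)CC[C@@](C)(O[Li])[C@@H]2C1 | intermediate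
20 | 3-{[(1S,4R,4aR,6R,8aS)-4-hydroxy-4,8a-dimethyl-6-(prop-1-en-2-yl)decahydronaphthalen-1-yl]methyl}-2,4,6-tris(methoxymethoxy)-5-(3-methylbutanoyl)benzaldehyde | C=C(C)[C@@H]1CC[C@@]2(C)[C@H](Cc3c(OCOC)c(C=O)c(OCOC)c(C(=O)CC(C)C)c3OCOC)CC[C@@](C)(O)[C@@H]2C1 | intermediate
21 | 2,4,6-trihydroxy-3-{[(1S,4R,4aR,6R,8aS)-4-hydroxy-4,8a-dimethyl-6-(prop-1-en-2-yl)decahydronaphthalen-1-yl]methyl}-5-(3-methylbutanoyl)benzaldehyde | C=C(C)[C@@H]1CC[C@@]2(C)[C@H](Cc3c(O)c(C=O)c(O)c(C(=O)CC(C)C)c3O)CC[C@@](C)(O)[C@@H]2C1 | target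

Total step count: 12. Longest linear sequence: 12 steps (1 → 2 → 6 → 8 → 10 → 11 → 13 → 14 → 15 → 16 → 18 → 20 → 21).

Steps most likely to fail

1. Step 10 (key step). The ketyl may be reduced on to the secondary alcohol before it adds to the unactivated vinyl group. The C6 radical may be reduced to an alkylsamarium, or may abstract an allylic hydrogen in a 1,5-shift, before ring A closes. The chair preference may also be too small, giving the cis-fused isomer. The fallback keeps the same ring-closing bond but makes it by polar chemistry; it sets out from ketone 14 and returns to the route at 18. Anti-Markovnikov hydroboration of the vinyl group with 9-BBN and oxidative work-up (NaBO3) should give the keto alcohol F1, and DMP oxidation the keto aldehyde F2. A proline-catalysed 6-enolexo aldol cyclisation (enamine of the aldehyde adding to the methyl ketone, anti product, formyl group equatorial) should close ring B to the hydroxy aldehyde F3. A Me2AlCl-promoted intramolecular carbonyl-ene reaction of the aldehyde with the trisubstituted alkene should then close ring A and create the isopropenyl group in the diol F4. Selective thiocarbonylation of the secondary alcohol with PhOC(S)Cl gives the thionocarbonate F5, and Barton–McCombie deoxygenation (Bu3SnH, AIBN) leads to 18.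

2. Step 11. The second lithiation may stay incomplete, or the alkyllithium may attack the aminal carbon or the excess DMF, so that mono-functionalised or doubly formylated material results. The fallback installs the two groups one at a time; it sets out from 18 and returns at 20. Lithiation (n-BuLi) and addition to 3-methylbutanal should give the benzylic alcohol F6; a second lithiation of its dianion (n-BuLi, TMEDA) and DMF should give the hydroxy aldehyde F7; DMP oxidation of the secondary benzylic alcohol, which leaves the tertiary alcohol untouched, gives 20.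

3. Step 4. The Lewis-acidic boron bromide may cleave the methoxymethyl ethers, the enolate geometry may erode, or the facial selectivity may be low, which would lower both diastereomeric and enantiomeric purity. The fallback replaces reagent control by a racemic rearrangement and resolution; it sets out from ester 8 and returns at acid 10. LDA and Me3SiCl in THF/DMPU (−78 °C → rt) give the Z(O)-silyl ketene acetal, whose Ireland–Claisen rearrangement should give the same diastereomer as the racemic acid F8. Salt formation with (S)-1-phenylethylamine and fractional crystallisation should give the ammonium salt F9 of the (2S,3R)-acid (taken from the mother liquor if it is the more soluble salt), and acidification frees 10.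

Further compounds
F1 | step 10 | (5S,6R)-6-(2-hydroxyethyl)-6,10-dimethyl-5-{[2,4,6-tris(methoxymethoxy)phenyl]methyl}undec-9-en-2-one | CC(C)=CCC[C@](C)(CCO)[C@H](Cc1c(OCOC)cc(OCOC)cc1OCOC)CCC(C)=O
F2 | step 10 | (5S,6R)-6,10-dimethyl-6-(2-oxoethyl)-5-{[2,4,6-tris(methoxymethoxy)phenyl]methyl}undec-9-en-2-one | CC(C)=CCC[C@](C)(CC=O)[C@H](Cc1c(OCOC)cc(OCOC)cc1OCOC)CCC(C)=O
F3 | step 10 | (1R,2R,5S,6S)-2-hydroxy-2,6-dimethyl-6-(4-methylpent-3-en-1-yl)-5-{[2,4,6-tris(methoxymethoxy)phenyl]methyl}cyclohexane-1-carbaldehyde | O=C[C@H]1[C@](C)(O)CC[C@@H](Cc2c(OCOC)cc(OCOC)cc2OCOC)[C@]1(C)CCC=C(C)C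
F4 | step 10 | (1R,4S,4aS,7S,8S,8aS)-1,4a-dimethyl-7-(prop-1-en-2-yl)-4-{[2,4,6-tris(methoxymethoxy)phenyl]methyl}decahydronaphthalene-1,8-diol | C=C(C)[C@@H]1CC[C@@]2(C)[C@H](Cc3c(OCOC)cc(OCOC)cc3OCOC)CC[C@@](C)(O)[C@@H]2[C@H]1O
F5 | step 10 | O-phenyl thionocarbonate of the secondary (C8) hydroxyl of F4 | C=C(C)[C@@H]1CC[C@@]2(C)[C@H](Cc3c(OCOC)cc(OCOC)cc3OCOC)CC[C@@](C)(O)[C@@H]2[C@H]1OC(=S)Oc1ccccc1
F6 | step 11 | (1R,4S,4aS,7R,8aR)-4-{[3-(1-hydroxy-3-methylbutyl)-2,4,6-tris(methoxymethoxy)phenyl]methyl}-1,4a-dimethyl-7-(prop-1-en-2-yl)decahydronaphthalen-1-ol, both carbinol epimers | C=C(C)[C@@H]1CC[C@@]2(C)[C@H](Cc3c(OCOC)cc(OCOC)c(C(O)CC(C)C)c3OCOC)CC[C@@](C)(O)[C@@H]2C1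
F7 | step 11 | 3-{[(1S,4R,4aR,6R,8aS)-4-hydroxy-4,8a-dimethyl-6-(prop-1-en-2-yl)decahydronaphthalen-1-yl]methyl}-5-(1-hydroxy-3-methylbutyl)-2,4,6-tris(methoxymethoxy)benzaldehyde, both carbinol epimers | C=C(C)[C@@H]1CC[C@@]2(C)[C@H](Cc3c(OCOC)c(C=O)c(OCOC)c(C(O)CC(C)C)c3OCOC)CC[C@@](C)(O)[C@@H]2C1
F8 | step 4 | racemic (2S,3R)/(2R,3S)-3-ethenyl-3,7-dimethyl-2-{[2,4,6-tris(methoxymethoxy)phenyl]methyl}oct-6-enoic acid | CC(C)=CCC[C@](C)(C=C)[C@H](Cc1c(OCOC)cc(OCOC)cc1OCOC)C(=O)O.CC(C)=CCC[C@@](C)(C=C)[C@@H](Cc1c(OCOC)cc(OCOC)cc1OCOC)C(=O)O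
F9 | step 4 | (S)-1-phenylethylammonium salt of acid 10 | CC(C)=CCC[C@](C)(C=C)[C@H](Cc1c(OCOC)cc(OCOC)cc1OCOC)C(=O)[O-].C[C@H]([NH3+])c1ccccc1
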